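**Two constants.** The constants I could read came from red and green, at readings of similar depth: starting material 69% in red at 20.0 min, 67% in green at 2.50 h. I took the loss as first order in [partner B], pseudo-first-order while [partner B] stays near its charge. Both runs changed [partner B] and temperature together, so that order was my assumption, not a reading. Dividing ln(charged/left) by time and [partner B] gave 0.856 M⁻¹ h⁻¹ in red and 0.191 M⁻¹ h⁻¹ in green, so the constant doubled every 6.46 K. Carried along that slope, it read 1.46 M⁻¹ h⁻¹ at 70 °C and 0.100 M⁻¹ h⁻¹ at 45 °C.

| setting | green | red | east | north-west | south-west |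
|---|---|---|---|---|---|
| starting material | 0.50 M | 0.50 M | 0.50 M | 0.50 M | 0.50 M |
| partner A | 0.60 M | 0.60 M | 0.600 M | 0.600 M | 0.600 M |
| partner B | 0.84 M | 1.3 M | 0.600 M | 0.600 M | 0.600 M |
| temperature | 51 °C | 65 °C |  | 70 °C | 45 °C |
| remark | run made earlier | run made earlier | at 70 °C until 25 min, from then on at 45 °C |  |  |
| time |  |  | 1.5 h | 1.5 h | 1.5 h |

- green (time / h: target / %, starting material / %): 0.333: 0, 94; 0.667: 2, 89; 1.00: 0, 85; 1.50: 3, 80; 2.50: 3, 67; 5.00: 15, 55
- red (time / min: target / %, starting material / %): 20.0: 1, 69; 40.0: 9, 53; 50.0: 14, 48; 80.0: 28, 35; 90.0: 24, 31; 120: 32, 26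

(scatter of a reading: 1.5 percentage points)



- the best flask by amount of target, in percent of the starting material charged; "all alike" if 1.5 percentage points covers them all (east / north-west / south-west / all alike)
- amount of target at the end, in percent of the starting material charged, east
- amount of target at the end, in percent of the starting material charged, north-west
- amount of target at the end, in percent of the starting material charged, south-west

**Next run.** The three flasks share their charges, so I compared one number for each: the dose, constant times [partner B] times time, summed over the temperature stages. North-west came to 1.32, east to 0.431 and south-west to 0.0902. Red had shown 1% target at a dose of 0.371 and 28% at 1.48. Because north-west's dose was the largest, I chose north-west as the flask to run and left the charges as they stood.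

**The forecast.** The forecast also named north-west, with 6% in east, 21% in north-west and 0.5% in south-west. Its grounds began: “The readings show a lag in target while starting material falls”.

**The result.** The best flask was north-west, with 4.70% in east, 16.2% in north-west and 0.205% in south-west, the same order as the doses.

    target → over-reaction product (k = 9.20 × 10⁻⁵ s⁻¹, Ea = 96.0 kJ mol⁻¹)
    starting material + partner B → open intermediate (k = 4.20 × 10⁻⁴ M⁻¹ s⁻¹, Ea = 89.0 kJ mol⁻¹)
    partner B + partner A → second intermediate (k = 4.50 × 10⁻⁴ M⁻¹ s⁻¹, Ea = 90.0 kJ mol⁻¹)
    target ⇌ isomer of the product (K = 0.660, k = 1.50 × 10⁻⁴ s⁻¹, Ea = 109 kJ mol⁻¹, ΔH = 0 kJ mol⁻¹)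
    open intermediate + second intermediate → target (k = 0.00150 M⁻¹ s⁻¹, Ea = 78.0 kJ mol⁻¹)
    (constants at 70 °C)

**Neighbour flask.** At constant [partner B], north-west's dose gave 26.7% starting material left, but the flask held 56%, with partner B at 16.8% of its own charge. A neighbour of east, charged with 2.4 M partner B, had a dose of 1.72, which gave 17.9% left. That flask held 24.1% starting material and 64.7% of its partner B, and it gave 28.3% target.

The runs are calculated with constants of no real substance.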